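Everything rests on cutting the side chain at C7'–C8' and C8'–C9' (chroman numbering; chain atoms C1' to C12' counted outward from C2). The feature exploited is the C8' methine, a methyl-bearing CH between the C7' methylene and the C9' carbonyl. It lies eight bonds from the C2 stereocentre of the dihydropyran ring (ring B), too remote for that centre to steer it. In one flask, two successive (+)-sparteine-directed lithiation–borylation homologations make both bonds, set C8' by reagent control and deliver the prenyl end as a C9' boronic ester, a masked ketone. The precursor is the primary C7' pinacol boronic ester of the (2R)-chroman, with its 3'E alkene and a triisopropylsilyl-protected phenol.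

Key step: step 11

Remark: the phenol is carried as a triisopropylsilyl ether, which should withstand the aqueous base of the cross-coupling and the alkaline peroxide better than a smaller silyl group and still leaves with buffered fluoride; ethyl 2,4,6-triisopropylbenzoate and (+)-sparteine are taken as purchased.

Step 1
Reactants: 1 2-methylhydroquinone
Product: 2 2-methyl-4-[(triisopropylsilyl)oxy]phenol
Conditions: TIPSCl (1.0 equiv), imidazole, DMF, 0 °C
Reagents that add atoms: chlorotriisopropylsilane, CC(C)[Si](Cl)(C(C)C)C(C)C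
Why: Silyl ether formation in which the bulky silyl chloride should prefer the hydroxyl group without an ortho substituent over the one flanked by the methyl group, the minor isomer and bis-ether being removed by chromatography.

Step 2
Reactants: 2 2-methyl-4-[(triisopropylsilyl)oxy]phenol
Product: 3 2-bromo-6-methyl-4-[(triisopropylsilyl)oxy]phenol
Conditions: NBS (1.0 equiv), i-Pr2NH (10 mol%), CH2Cl2, 0 °C
Reagents that add atoms: N-bromosuccinimide, O=C1CCC(=O)N1Br
Why: Amine-mediated ortho-bromination of a phenol (electrophilic aromatic substitution), directed by the free hydroxyl group to its only open ortho position, since its para position is blocked and the bulky silyl ether shields its own neighbours.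

Step 3
Reactants: 4 (R)-linalool; 3 2-bromo-6-methyl-4-[(triisopropylsilyl)oxy]phenol
Product: 6 2-[(3R)-3-hydroxy-3,7-dimethyloct-6-en-1-yl]-6-methyl-4-[(triisopropylsilyl)oxy]phenol, via alkyl-9-BBN adduct 5 (not isolated)
Conditions: 4, 9-BBN, THF, 0 °C to rt; then 3, Pd(OAc)2 (5 mol%), SPhos (10 mol%), K3PO4 (aq.), THF, 60 °C
Reagents that add atoms: none
Why: Anti-Markovnikov hydroboration of the monosubstituted alkene by 9-BBN (the trisubstituted alkene reacts far more slowly) followed by B-alkyl Suzuki–Miyaura coupling with the aryl bromide, neither event touching the carbinol stereocentre taken from linalool.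

Step 4
Reactants: 6 2-[(3R)-3-hydroxy-3,7-dimethyloct-6-en-1-yl]-6-methyl-4-[(triisopropylsilyl)oxy]phenol
Product: 7 2-[(3R)-3-hydroxy-3,7-dimethyloct-6-en-1-yl]-6-methyl-4-[(triisopropylsilyl)oxy]phenyl trifluoromethanesulfonate
Conditions: PhNTf2, Cs2CO3, MeCN, rt
Reagents that add atoms: N-phenylbis(trifluoromethanesulfonimide), O=S(=O)(N(c1ccccc1)S(=O)(=O)C(F)(F)F)C(F)(F)F
Why: Phenol triflation with a mild triflyl-transfer reagent, which should take the phenoxide and leave the hindered tertiary alcohol alone.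

Step 5
Reactants: 7 2-[(3R)-3-hydroxy-3,7-dimethyloct-6-en-1-yl]-6-methyl-4-[(triisopropylsilyl)oxy]phenyl trifluoromethanesulfonate
Product: 8 (2R)-2,8-dimethyl-2-(4-methylpent-3-en-1-yl)-6-[(triisopropylsilyl)oxy]chroman
Conditions: Pd(OAc)2 (5 mol%), 2-(di-tert-butylphosphino)-1,1'-binaphthyl (7.5 mol%), K3PO4, toluene, 90 °C
Reagents that add atoms: none
Why: Buchwald-type Pd-catalysed intramolecular aryl C–O coupling closes ring B by forming the aryl C8a–O1 bond, so the C2 configuration is carried over unchanged, and the tertiary alkoxide has no hydrogen on its carbinol carbon for β-hydride elimination.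

Step 6
Reactants: 8 (2R)-2,8-dimethyl-2-(4-methylpent-3-en-1-yl)-6-[(triisopropylsilyl)oxy]chroman
Product: 9 (2E)-5-{(2R)-2,8-dimethyl-6-[(triisopropylsilyl)oxy]chroman-2-yl}-2-methylpent-2-en-1-ol
Conditions: SeO2 (0.2 equiv), t-BuOOH (2 equiv), salicylic acid (0.1 equiv), CH2Cl2, 0 °C to rt
Reagents that add atoms: tert-butyl hydroperoxide, CC(C)(C)OO (net oxygen source, passed on through SeO2, O=[Se]=O)
Why: SeO2 allylic hydroxylation (ene reaction then [2,3]-sigmatropic shift), which on a gem-dimethyl trisubstituted alkene oxidises the (E)-methyl group and so defines the 3'E geometry with C5' as the new CH2OH.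

Step 7
Reactants: 9 (2E)-5-{(2R)-2,8-dimethyl-6-[(triisopropylsilyl)oxy]chroman-2-yl}-2-methylpent-2-en-1-ol
Product: 10 (2R)-2-[(3E)-5-bromo-4-methylpent-3-en-1-yl]-2,8-dimethyl-6-[(triisopropylsilyl)oxy]chroman
Conditions: CBr4, PPh3, CH2Cl2, 0 °C
Reagents that add atoms: carbon tetrabromide, BrC(Br)(Br)Br
Why: Appel bromination of a primary allylic alcohol under neutral conditions, which should keep the alkene position and geometry and spare the aryl silyl ether.

Step 8
Reactants: 10 (2R)-2-[(3E)-5-bromo-4-methylpent-3-en-1-yl]-2,8-dimethyl-6-[(triisopropylsilyl)oxy]chroman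
Product: 11 (2R)-2,8-dimethyl-2-[(3E)-4-methylhepta-3,6-dien-1-yl]-6-[(triisopropylsilyl)oxy]chroman
Conditions: CH2=CHMgBr (1.5 equiv), CuI (10 mol%), THF, −30 to 0 °C
Reagents that add atoms: vinylmagnesium bromide, C=C[Mg]Br
Why: Cu-catalysed allylic substitution of a primary allylic bromide by a Grignard reagent, expected to attack the CH2Br carbon directly (SN2 mode) with the alkene geometry kept, giving the skipped diene that holds C6' and C7'.

Step 9
Reactants: 11 (2R)-2,8-dimethyl-2-[(3E)-4-methylhepta-3,6-dien-1-yl]-6-[(triisopropylsilyl)oxy]chroman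
Product: 12 (2R)-2,8-dimethyl-2-[(3E)-4-methyl-7-(4,4,5,5-tetramethyl-1,3,2-dioxaborolan-2-yl)hept-3-en-1-yl]-6-[(triisopropylsilyl)oxy]chroman
Conditions: HBpin (1.2 equiv), [Ir(cod)Cl]2 (1.5 mol%), dppm (3 mol%), CH2Cl2, rt
Reagents that add atoms: pinacolborane, [H]B1OC(C)(C)C(C)(C)O1
Why: Ir-catalysed anti-Markovnikov hydroboration, selective for the monosubstituted alkene over the trisubstituted 3'-alkene, places boron on the terminal C7'.

Step 10
Reactants: 13 4-methylpent-3-en-1-ol; 14 2,4,6-triisopropylbenzoyl chloride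
Product: 15 4-methylpent-3-en-1-yl 2,4,6-triisopropylbenzoate
Conditions: Et3N, DMAP (0.2 equiv), CH2Cl2, reflux
Reagents that add atoms: none
Why: DMAP-catalysed acylation of a primary alcohol with the hindered acyl chloride gives the benzoate whose bulk later blocks attack at the carbonyl group and directs lithiation to the OCH2 group.

Step 11
Reactants: 12 (2R)-2,8-dimethyl-2-[(3E)-4-methyl-7-(4,4,5,5-tetramethyl-1,3,2-dioxaborolan-2-yl)hept-3-en-1-yl]-6-[(triisopropylsilyl)oxy]chroman; 16 ethyl 2,4,6-triisopropylbenzoate; 15 4-methylpent-3-en-1-yl 2,4,6-triisopropylbenzoate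
Product: 18 (2R)-2,8-dimethyl-2-[(3E,8S,9S)-4,8,12-trimethyl-9-(4,4,5,5-tetramethyl-1,3,2-dioxaborolan-2-yl)trideca-3,11-dien-1-yl]-6-[(triisopropylsilyl)oxy]chroman, via C8' boronic ester 17 (not isolated)
Conditions: 16 (1.3 equiv), (+)-sparteine, s-BuLi (1.2 equiv), Et2O, −78 °C; 12, −78 °C to rt; recooled to −78 °C and combined by cannula with lithiated 15 [15 (1.6 equiv), (+)-sparteine, s-BuLi (1.5 equiv), Et2O, −78 °C]; −78 to 35 °C
Reagents that add atoms: none
Why: Each benzoate is deprotonated next to oxygen by s-BuLi/(+)-sparteine to a carbenoid that is configurationally stable at −78 °C, adds to boron with retention to give a boronate complex, and on warming lets the carbon on boron shift to the carbenoid carbon anti to the departing carboxylate, so the first pass makes C7'–C8' and the second C8'–C9' (1,2-metallate rearrangement). The closest known reaction type is the iterative lithiation–borylation homologation of pinacol boronic esters with sparteine-complexed lithiated triisopropylbenzoates, run here twice without work-up; no ring is closed. C8' is set as S by the ligand alone, since (+)-sparteine removes the pro-R proton of 16, borylation retains and the shift inverts the carbenoid carbon, after which C8' migrates to C9' with retention; C9' is set as S in the same way by the second carbenoid and is erased at the ketone stage. The C2 centre, eight bonds away, cannot bias either event, so the diastereomer ratio should mirror the enantiomeric purity of the carbenoids. The step needs one insertion per pass and deprotonation at OCH2 instead of the allylic CH2 of 15, which are secured by keeping each benzoate in slight excess over s-BuLi, by completing boronate formation at −78 °C so that surplus carbenoid decays on warming before 17 is released, and by the carboxylate-directed lithiation. Substrate 12 offers only boron as an electrophilic site, its aryl silyl ether, chroman ether and trisubstituted alkene being inert to the carbenoids at low temperature.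

Step 12
Reactants: 18 (2R)-2,8-dimethyl-2-[(3E,8S,9S)-4,8,12-trimethyl-9-(4,4,5,5-tetramethyl-1,3,2-dioxaborolan-2-yl)trideca-3,11-dien-1-yl]-6-[(triisopropylsilyl)oxy]chroman
Product: 19 (2R)-2-[(3E,8S,9S)-9-hydroxy-4,8,12-trimethyltrideca-3,11-dien-1-yl]-2,8-dimethyl-6-[(triisopropylsilyl)oxy]chroman
Conditions: H2O2 (30%), NaOH (2 M), THF, 0 °C
Reagents that add atoms: hydrogen peroxide, OO
Why: Alkaline peroxide oxidation of the C–B bond (hydroperoxide adds to boron, C9' shifts to oxygen with retention), which should leave the alkenes and the bulky aryl silyl ether untouched in the cold.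

Step 13
Reactants: 19 (2R)-2-[(3E,8S,9S)-9-hydroxy-4,8,12-trimethyltrideca-3,11-dien-1-yl]-2,8-dimethyl-6-[(triisopropylsilyl)oxy]chroman
Product: 20 (2R)-2,8-dimethyl-2-[(3E,8S)-4,8,12-trimethyl-9-oxotrideca-3,11-dien-1-yl]-6-[(triisopropylsilyl)oxy]chroman
Conditions: Dess–Martin periodinane, pyridine, CH2Cl2, 0 °C
Reagents that add atoms: none
Why: Dess–Martin oxidation under buffered, non-enolising conditions should give the β,γ-unsaturated ketone without moving the C11'=C12' alkene into conjugation or epimerising C8', while the C9' centre is removed on purpose.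

Step 14
Reactants: 20 (2R)-2,8-dimethyl-2-[(3E,8S)-4,8,12-trimethyl-9-oxotrideca-3,11-dien-1-yl]-6-[(triisopropylsilyl)oxy]chroman
Product: 21 (2R)-2,8-dimethyl-2-[(3E,8S)-4,8,12-trimethyl-9-oxotrideca-3,11-dien-1-yl]chroman-6-ol
Conditions: TBAF, AcOH (1 equiv each), THF, 0 °C to rt
Reagents that add atoms: none
Why: Fluoride cleavage of the aryl silyl ether, with acetic acid buffering fluoride and phenoxide basicity so that neither C8' epimerisation nor conjugation of the β,γ-enone should occur.

Compound list
1 | 2-methylhydroquinone (2-methylbenzene-1,4-diol) | Cc1cc(O)ccc1O | starting material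
2 | 2-methyl-4-[(triisopropylsilyl)oxy]phenol | Cc1cc(O[Si](C(C)C)(C(C)C)C(C)C)ccc1O | intermediate
3 | 2-bromo-6-methyl-4-[(triisopropylsilyl)oxy]phenol | Cc1cc(O[Si](C(C)C)(C(C)C)C(C)C)cc(Br)c1O | intermediate
4 | (R)-linalool, (3R)-3,7-dimethylocta-1,6-dien-3-ol | CC(C)=CCC[C@](O)(C)C=C | starting material
5 | 9-[(3S)-3-hydroxy-3,7-dimethyloct-6-en-1-yl]-9-borabicyclo[3.3.1]nonane (same spatial arrangement as in 4; the descriptor changes only because boron ranks below carbon) | CC(C)=CCC[C@](O)(C)CCB1C2CCCC1CCC2 | intermediate (not isolated)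
6 | 2-[(3R)-3-hydroxy-3,7-dimethyloct-6-en-1-yl]-6-methyl-4-[(triisopropylsilyl)oxy]phenol | CC(C)=CCC[C@](O)(C)CCc1cc(O[Si](C(C)C)(C(C)C)C(C)C)cc(C)c1O | intermediate
7 | 2-[(3R)-3-hydroxy-3,7-dimethyloct-6-en-1-yl]-6-methyl-4-[(triisopropylsilyl)oxy]phenyl trifluoromethanesulfonate | CC(C)=CCC[C@](O)(C)CCc1cc(O[Si](C(C)C)(C(C)C)C(C)C)cc(C)c1OS(=O)(=O)C(F)(F)F | intermediate
8 | (2R)-2,8-dimethyl-2-(4-methylpent-3-en-1-yl)-6-[(triisopropylsilyl)oxy]chroman | CC(C)=CCC[C@]1(C)CCc2cc(O[Si](C(C)C)(C(C)C)C(C)C)cc(C)c2O1 | intermediate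
9 | (2E)-5-{(2R)-2,8-dimethyl-6-[(triisopropylsilyl)oxy]chroman-2-yl}-2-methylpent-2-en-1-ol | OC/C(C)=C/CC[C@]1(C)CCc2cc(O[Si](C(C)C)(C(C)C)C(C)C)cc(C)c2O1 | intermediate
10 | (2R)-2-[(3E)-5-bromo-4-methylpent-3-en-1-yl]-2,8-dimethyl-6-[(triisopropylsilyl)oxy]chroman | BrC/C(C)=C/CC[C@]1(C)CCc2cc(O[Si](C(C)C)(C(C)C)C(C)C)cc(C)c2O1 | intermediate
11 | (2R)-2,8-dimethyl-2-[(3E)-4-methylhepta-3,6-dien-1-yl]-6-[(triisopropylsilyl)oxy]chroman | C=CC/C(C)=C/CC[C@]1(C)CCc2cc(O[Si](C(C)C)(C(C)C)C(C)C)cc(C)c2O1 | intermediate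
12 | (2R)-2,8-dimethyl-2-[(3E)-4-methyl-7-(4,4,5,5-tetramethyl-1,3,2-dioxaborolan-2-yl)hept-3-en-1-yl]-6-[(triisopropylsilyl)oxy]chroman | CC1(C)OB(CCC/C(C)=C/CC[C@]2(C)CCc3cc(O[Si](C(C)C)(C(C)C)C(C)C)cc(C)c3O2)OC1(C)C | intermediate
13 | 4-methylpent-3-en-1-ol | CC(C)=CCCO | starting material
14 | 2,4,6-triisopropylbenzoyl chloride | CC(C)c1cc(C(C)C)c(C(=O)Cl)c(C(C)C)c1 | starting material
15 | 4-methylpent-3-en-1-yl 2,4,6-triisopropylbenzoate | CC(C)=CCCOC(=O)c1c(C(C)C)cc(C(C)C)cc1C(C)C | intermediate
16 | ethyl 2,4,6-triisopropylbenzoate | CCOC(=O)c1c(C(C)C)cc(C(C)C)cc1C(C)C | starting material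
17 | (2R)-2,8-dimethyl-2-[(3E,8S)-4-methyl-8-(4,4,5,5-tetramethyl-1,3,2-dioxaborolan-2-yl)non-3-en-1-yl]-6-[(triisopropylsilyl)oxy]chroman | CC1(C)OB([C@@H](C)CCC/C(C)=C/CC[C@]2(C)CCc3cc(O[Si](C(C)C)(C(C)C)C(C)C)cc(C)c3O2)OC1(C)C | intermediate (not isolated)
18 | (2R)-2,8-dimethyl-2-[(3E,8S,9S)-4,8,12-trimethyl-9-(4,4,5,5-tetramethyl-1,3,2-dioxaborolan-2-yl)trideca-3,11-dien-1-yl]-6-[(triisopropylsilyl)oxy]chroman | CC(C)=CC[C@H](B1OC(C)(C)C(C)(C)O1)[C@@H](C)CCC/C(C)=C/CC[C@]2(C)CCc3cc(O[Si](C(C)C)(C(C)C)C(C)C)cc(C)c3O2 | intermediate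
19 | (2R)-2-[(3E,8S,9S)-9-hydroxy-4,8,12-trimethyltrideca-3,11-dien-1-yl]-2,8-dimethyl-6-[(triisopropylsilyl)oxy]chroman | CC(C)=CC[C@H](O)[C@@H](C)CCC/C(C)=C/CC[C@]2(C)CCc3cc(O[Si](C(C)C)(C(C)C)C(C)C)cc(C)c3O2 | intermediate
20 | (2R)-2,8-dimethyl-2-[(3E,8S)-4,8,12-trimethyl-9-oxotrideca-3,11-dien-1-yl]-6-[(triisopropylsilyl)oxy]chroman | CC(C)=CCC(=O)[C@@H](C)CCC/C(C)=C/CC[C@]2(C)CCc3cc(O[Si](C(C)C)(C(C)C)C(C)C)cc(C)c3O2 | intermediate
21 | (2R)-2,8-dimethyl-2-[(3E,8S)-4,8,12-trimethyl-9-oxotrideca-3,11-dien-1-yl]chroman-6-ol (CNP0280076.1) | CC(C)=CCC(=O)[C@@H](C)CCC/C(C)=C/CC[C@]1(C)CCc2cc(O)cc(C)c2O1 | target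

Total step count: 14. Longest linear sequence: 13 steps (steps 1 to 9 and 11 to 14, from 1 to 21); step 10 is a one-step side branch.

Steps most likely to fail

Step 11. The sparteine-bound second carbenoid may be slow to capture the hindered secondary boronic ester, surplus first carbenoid may insert twice, or the carbenoid may lose its configuration before capture. The fallback sets out from 12 (with 16 and 15) and returns at 18. It generates the carbenoids free of diamine by tin–lithium exchange. Each benzoate is first deprotonated with s-BuLi/(+)-sparteine at −78 °C and quenched with Me3SnCl, which should give (1R)-1-(trimethylstannyl)ethyl 2,4,6-triisopropylbenzoate F1 from 16 and (1R)-4-methyl-1-(trimethylstannyl)pent-3-en-1-yl 2,4,6-triisopropylbenzoate F2 from 15. Both stannanes can be purified, and their enantiomeric purity raised, before use. Treatment of F1 with n-BuLi in Et2O at −78 °C (exchange with retention), addition of 12 and warming should give 17. The same operation with F2 on 17 should give 18. The unligated carbenoid is smaller and should add more readily to the secondary boronic ester, and no s-BuLi is present at any time.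

Step 5. The triflate may be cleaved at sulfur by the base, returning 6, or oxidative addition of the doubly ortho-substituted, electron-rich aryl triflate to zerovalent palladium may be slow. The fallback sets out from 4 (through its borane 5) and purchased 4-amino-3-methylphenol (Cc1cc(O)ccc1N) and returns at 8. It replaces the triflate by an aryl chloride that is in place before the cross-coupling.
- O-Silylation of the aminophenol (TIPSCl, imidazole) should give 2-methyl-4-[(triisopropylsilyl)oxy]aniline F3.
- NBS bromination ortho to the amino group should give 2-bromo-6-methyl-4-[(triisopropylsilyl)oxy]aniline F4.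
- Sandmeyer chlorination (t-BuONO, CuCl2, MeCN) should give 1-bromo-2-chloro-3-methyl-5-[(triisopropylsilyl)oxy]benzene F5.
- Suzuki–Miyaura coupling of 5 at the C–Br bond (PdCl2(dppf), aqueous K3PO4), chemoselective over C–Cl, should give (3R)-1-{2-chloro-3-methyl-5-[(triisopropylsilyl)oxy]phenyl}-3,7-dimethyloct-6-en-3-ol F6.
- Pd-catalysed intramolecular C–O coupling of the aryl chloride with the tertiary alcohol (Pd(OAc)2, 2-(di-tert-butylphosphino)-1,1'-binaphthyl, Cs2CO3, toluene) should close ring B to 8 with C2 untouched.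

Step 6. The allylic oxidation may stall at partial conversion, run on to the enal, or attack the C2' methylene. The fallback sets out from 8 and returns at 9, and rebuilds the alkene instead of oxidising next to it.
- Oxidative cleavage of the prenyl alkene (OsO4 catalytic, NaIO4, 2,6-lutidine, dioxane/water) should give 3-{(2S)-2,8-dimethyl-6-[(triisopropylsilyl)oxy]chroman-2-yl}propanal F7. The descriptor changes by priority only; the spatial arrangement is the same.
- Wittig olefination with ethyl 2-(triphenylphosphoranylidene)propanoate, which is E-selective for a stabilised ylide, should give ethyl (2E)-5-{(2R)-2,8-dimethyl-6-[(triisopropylsilyl)oxy]chroman-2-yl}-2-methylpent-2-enoate F8.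
- Reduction with diisobutylaluminium hydride in CH2Cl2 at −78 °C should give 9.

Further compounds
F1 | step 11 | (1R)-1-(trimethylstannyl)ethyl 2,4,6-triisopropylbenzoate | C[Sn](C)(C)[C@H](C)OC(=O)c1c(C(C)C)cc(C(C)C)cc1C(C)C
F2 | step 11 | (1R)-4-methyl-1-(trimethylstannyl)pent-3-en-1-yl 2,4,6-triisopropylbenzoate | C[Sn](C)(C)[C@H](CC=C(C)C)OC(=O)c1c(C(C)C)cc(C(C)C)cc1C(C)C
F3 | step 5 | 2-methyl-4-[(triisopropylsilyl)oxy]aniline | Cc1cc(O[Si](C(C)C)(C(C)C)C(C)C)ccc1N
F4 | step 5 | 2-bromo-6-methyl-4-[(triisopropylsilyl)oxy]aniline | Cc1cc(O[Si](C(C)C)(C(C)C)C(C)C)cc(Br)c1N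
F5 | step 5 | 1-bromo-2-chloro-3-methyl-5-[(triisopropylsilyl)oxy]benzene | Cc1cc(O[Si](C(C)C)(C(C)C)C(C)C)cc(Br)c1Cl
F6 | step 5 | (3R)-1-{2-chloro-3-methyl-5-[(triisopropylsilyl)oxy]phenyl}-3,7-dimethyloct-6-en-3-ol | CC(C)=CCC[C@](O)(C)CCc1cc(O[Si](C(C)C)(C(C)C)C(C)C)cc(C)c1Cl
F7 | step 6 | 3-{(2S)-2,8-dimethyl-6-[(triisopropylsilyl)oxy]chroman-2-yl}propanal | O=CCC[C@]1(C)CCc2cc(O[Si](C(C)C)(C(C)C)C(C)C)cc(C)c2O1
F8 | step 6 | ethyl (2E)-5-{(2R)-2,8-dimethyl-6-[(triisopropylsilyl)oxy]chroman-2-yl}-2-methylpent-2-enoate | CCOC(=O)/C(C)=C/CC[C@]1(C)CCc2cc(O[Si](C(C)C)(C(C)C)C(C)C)cc(C)c2O1
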